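**Plan**

1. Retrosynthesis: the 1,2-dioxane is opened at O–C6 and at the peroxyhemiketal O–C3 (H2O2 across an E-C5=C6 alkene and the C3 ketone), the chain is cut at C6–C7, and the γ-lactone is cut at C2–C3 and O–C4 together.
2. Enabling feature: in the lactone ring C4 is a fully substituted carbon carrying the ring oxygen, next to C3 at the carbonyl level. C3/C4 is therefore a latent α-oxy-acyl bis-electrophile, the gem-dichloroepoxide of a CH3(CCl3)C–OH carbinol, which a malonate half-ester can annulate as O- then C-nucleophile.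
3. Forward order: alkynylation of trichloroacetone, lactone ring by the annulation, vinyl iodide, Negishi union with the C7–C14 chain, 1,2-dioxane ring last.
4. Stereochemistry: C4 by catalytic enantioselective alkynylation, inverted once in the annulation; C8 bought as (S)-3-bromo-2-methylpropan-1-ol; C6 and C3 relayed from C4 in the last ring closure (chair, E-alkene geometry, anti addition); both E-alkenes from syn carbo- or hydrometalation.

Key step: step 2

Remark: atoms are numbered C1 (lactone C=O), C2 (CH2), C3 (peroxyhemiketal carbon), C4 (CH3, lactone O), C5 (CH2), C6 (CH3, peroxide O), C7–C14 (chain, phenyl on C14); after step 11 only neutral or mildly acidic conditions are used, because base would open the peroxyhemiketal to the tetronate.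

**Route**

Step 1
Reactants: 1 1,1,1-trichloropropan-2-one; 2 propyne
Product: 3 (S)-1,1,1-trichloro-2-methylpent-3-yn-2-ol
Conditions: 2 (excess), (iPr-phebox)Rh(OAc)2(H2O) (3 mol %; phebox = 2,6-bis(4-isopropyl-4,5-dihydrooxazol-2-yl)phenyl; the ligand antipode that gives the S carbinol), Et2O, 25 °C, sealed vessel
Reagents that add atoms: none
Why: Catalytic enantioselective direct alkynylation of an activated trihalomethyl ketone under base-free conditions, in which the rhodium acetylide adds to the ketone inside the chiral pincer pocket and the large CCl3 versus small CH3 difference should set C4.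

Step 2
Reactants: 3 (S)-1,1,1-trichloro-2-methylpent-3-yn-2-ol; 4 3-tert-butoxy-3-oxopropanoic acid (mono-tert-butyl malonate)
Product: 7 tert-butyl (R)-4-hydroxy-5-methyl-2-oxo-5-(prop-1-yn-1-yl)-2,5-dihydrofuran-3-carboxylate, via gem-dichloroepoxide 5 (not isolated), via acyl chloride 6 (not isolated)
Conditions: 4 (3 equiv), DBU (6 equiv), MeCN, 0 to 25 °C; dilute HCl work-up
Reagents that add atoms: none
Why: Proposed new method: DBU turns 3 into its alkoxide, which closes onto the CCl3 group to give gem-dichloroepoxide 5; the carboxylate of 4 opens 5 at the tertiary propargylic carbon anti to the epoxide oxygen (new O–C4 bond), the epoxide oxygen collapses to acyl chloride 6, and the malonate CH2, acidic only once its carboxylate has been alkylated, is C-acylated by that acyl chloride (new C2–C3 bond) to give the enolised furan-2,4-dione 7. The closest known reaction types are the Jocic–Reeve, Corey–Link and Bargellini reactions, where a heteroatom nucleophile and then a second nucleophile add to the same dichloroepoxide, and the Rathke C-acylation of malonates by acyl chlorides; a malonate half-ester acting as O- and then C-nucleophile on one such epoxide has not been shown. The one ring that is closed, the furanone, forms by 5-exo-trig attack of C2 on the acyl chloride carbon C3. The only new stereocentre, C4, is under substrate control: the SN2 opening of 5 is stereospecific, so (S)-3 should give (R) at C4 by a single inversion. The step needs O- before C-alkylation and carboxylate rather than liberated chloride as the nucleophile at C4, which the monoanionic half-ester (no enolate present at that stage) used in excess secures, while the internal alkyne offers no acidic C–H to the base.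

Step 3
Reactants: 7 tert-butyl (R)-4-hydroxy-5-methyl-2-oxo-5-(prop-1-yn-1-yl)-2,5-dihydrofuran-3-carboxylate
Product: 9 (R)-4-hydroxy-5-methyl-5-(prop-1-yn-1-yl)furan-2(5H)-one, via carboxylic acid 8 (not isolated)
Conditions: TFA, CH2Cl2, 25 °C; then toluene, 80 °C
Reagents that add atoms: none
Why: Acidolysis of the tert-butyl ester gives the vinylogous β-keto acid 8, which should decarboxylate on warming (classical dealkoxycarbonylation of 3-carboxytetronic acids) without touching C4.

Step 4
Reactants: 9 (R)-4-hydroxy-5-methyl-5-(prop-1-yn-1-yl)furan-2(5H)-one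
Product: 10 (R)-4-(methoxymethoxy)-5-methyl-5-(prop-1-yn-1-yl)furan-2(5H)-one
Conditions: MOMCl, i-Pr2NEt, CH2Cl2, 0 °C
Reagents that add atoms: chloromethyl methyl ether, COCCl
Why: O-alkylation of the vinylogous acid by a hard oxocarbenium-type electrophile masks the acidic, iodine-sensitive enol for the organometallic steps.

Step 5
Reactants: 10 (R)-4-(methoxymethoxy)-5-methyl-5-(prop-1-yn-1-yl)furan-2(5H)-one
Product: 12 (R)-5-[(E)-2-iodoprop-1-en-1-yl]-4-(methoxymethoxy)-5-methylfuran-2(5H)-one, via alkenylzirconocene chloride 11 (not isolated)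
Conditions: Cp2Zr(H)Cl (1.5 equiv), THF, 25 to 40 °C; then I2, THF, 0 °C
Reagents that add atoms: iodine, II
Why: Hydrozirconation with the Schwartz reagent adds H and Zr syn, with zirconium on the methyl-bearing alkyne carbon remote from the quaternary centre, and iodinolysis with retention should give the E vinyl iodide in which CH3 is cis to C4.

Step 6
Reactants: 13 but-3-yn-1-ol; 14 benzyl chloride
Product: 16 (E)-3-methyl-5-phenylpent-3-en-1-ol, via alkenylalane 15 (not isolated)
Conditions: Me3Al (3 equiv), Cp2ZrCl2 (0.3 equiv), CH2Cl2, 0 to 25 °C; then 14, Pd(PPh3)4 (3 mol %), THF, 25 °C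
Reagents that add atoms: trimethylaluminium, C[Al](C)C
Why: Negishi zirconium-catalysed syn carboalumination of the terminal alkyne (methyl to the internal carbon) followed by coupling of the alkenylalane with benzyl chloride under zerovalent palladium catalysis, with retention, should give the E trisubstituted alkene C12=C13.

Step 7
Reactants: 16 (E)-3-methyl-5-phenylpent-3-en-1-ol
Product: 17 (E)-(5-bromo-3-methylpent-2-en-1-yl)benzene
Conditions: CBr4, PPh3, CH2Cl2, 0 °C
Reagents that add atoms: carbon tetrabromide, BrC(Br)(Br)Br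
Why: Appel bromination of a primary homoallylic alcohol under neutral conditions leaves the alkene geometry intact.

Step 8
Reactants: 17 (E)-(5-bromo-3-methylpent-2-en-1-yl)benzene; 18 (S)-3-bromo-2-methylpropan-1-ol
Product: 21 (R,E)-2,6-dimethyl-8-phenyloct-6-en-1-ol, via Grignard reagent 19 (not isolated), via magnesium alkoxide 20 (not isolated)
Conditions: 17, Mg, THF, 25 to 40 °C (gives 19); 18, i-PrMgCl (1.0 equiv), THF, −20 °C (gives 20); 19 (1.5 equiv) added to 20, Li2CuCl4 (3 mol %), THF, −20 to 25 °C
Reagents that add atoms: none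
Why: Kochi-type copper-catalysed sp3–sp3 coupling of a primary Grignard reagent with the primary bromide of the pre-formed magnesium alkoxide forms C9–C10, and the C8 stereocentre, bought with 18, is not touched.

Step 9
Reactants: 21 (R,E)-2,6-dimethyl-8-phenyloct-6-en-1-ol
Product: 22 (R,E)-(8-iodo-3,7-dimethyloct-2-en-1-yl)benzene
Conditions: I2, PPh3, imidazole, CH2Cl2, 0 to 25 °C
Reagents that add atoms: iodine, II
Why: Appel-type iodination of the primary alcohol gives the iodide needed for lithium–iodine exchange.

Step 10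
Reactants: 22 (R,E)-(8-iodo-3,7-dimethyloct-2-en-1-yl)benzene; 12 (R)-5-[(E)-2-iodoprop-1-en-1-yl]-4-(methoxymethoxy)-5-methylfuran-2(5H)-one
Product: 25 (R)-4-(methoxymethoxy)-5-methyl-5-[(1E,4R,8E)-2,4,8-trimethyl-10-phenyldeca-1,8-dien-1-yl]furan-2(5H)-one, via alkyllithium 23 (not isolated), via alkylzinc chloride 24 (not isolated)
Conditions: 22, t-BuLi (2.1 equiv), Et2O, −78 °C; ZnCl2, THF, −78 to 25 °C; then 12, Pd(PPh3)4 (5 mol %), THF, 25 °C
Reagents that add atoms: none
Why: Lithium–iodine exchange, transmetalation to zinc and Negishi sp3–sp2 coupling (zerovalent palladium) with retention of the vinyl iodide geometry joins C6 to C7 and should give the E-C5=C6 alkene, the lactone being inert to the organozinc.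

Step 11
Reactants: 25 (R)-4-(methoxymethoxy)-5-methyl-5-[(1E,4R,8E)-2,4,8-trimethyl-10-phenyldeca-1,8-dien-1-yl]furan-2(5H)-one
Product: 26 (R)-4-hydroxy-5-methyl-5-[(1E,4R,8E)-2,4,8-trimethyl-10-phenyldeca-1,8-dien-1-yl]furan-2(5H)-one
Conditions: 1 M HCl, THF, 25 °C
Reagents that add atoms: none
Why: The methoxymethyl enol ether is an acyl-acetal-type vinylogous ester and should hydrolyse under acid mild enough to leave both alkenes and the tertiary allylic lactone C–O bond alone.

Step 12
Reactants: 26 (R)-4-hydroxy-5-methyl-5-[(1E,4R,8E)-2,4,8-trimethyl-10-phenyldeca-1,8-dien-1-yl]furan-2(5H)-one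
Product: 29 CNP0361739.2 (target), via perhydrate 27 (not isolated), via organomercurial 28 (not isolated)
Conditions: H2O2 (anhydrous, in Et2O, 1.5 equiv), Hg(OAc)2 (1.05 equiv), HClO4 (cat.), CH2Cl2, −20 to 0 °C; water wash; then Bu3SnH (2.5 equiv), CH2Cl2, −20 to 0 °C
Reagents that add atoms: hydrogen peroxide, OO
Why: Cycloperoxymercuration–demercuration, in which the keto tautomer adds H2O2 to give perhydrate 27, whose hydroperoxy oxygen opens the mercurinium ion of the proximal alkene at tertiary C6 (6-endo, Markovnikov, anti) through a chair with the C4 methyl equatorial and the lactone oxygen axial, so that the E geometry should place the C6 methyl axial and cis to the lactone oxygen (C6 R) while the cis ring fusion fixes C3, before tin hydride replaces mercury by hydrogen.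

**Compound list**

1 | 1,1,1-trichloropropan-2-one | CC(=O)C(Cl)(Cl)Cl | starting material
2 | propyne | CC#C | starting material
3 | (S)-1,1,1-trichloro-2-methylpent-3-yn-2-ol | CC#C[C@](C)(O)C(Cl)(Cl)Cl | intermediate
4 | 3-tert-butoxy-3-oxopropanoic acid (mono-tert-butyl malonate) | OC(=O)CC(=O)OC(C)(C)C | starting material
5 | (S)-2,2-dichloro-3-methyl-3-(prop-1-yn-1-yl)oxirane | CC#C[C@]1(C)OC1(Cl)Cl | intermediate
6 | 1-tert-butyl 3-[(R)-1-chloro-2-methyl-1-oxopent-3-yn-2-yl] propanedioate | CC#C[C@@](C)(OC(=O)CC(=O)OC(C)(C)C)C(Cl)=O | intermediate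
7 | tert-butyl (R)-4-hydroxy-5-methyl-2-oxo-5-(prop-1-yn-1-yl)-2,5-dihydrofuran-3-carboxylate | CC#C[C@@]1(C)OC(=O)C(C(=O)OC(C)(C)C)=C1O | intermediate
8 | (R)-4-hydroxy-5-methyl-2-oxo-5-(prop-1-yn-1-yl)-2,5-dihydrofuran-3-carboxylic acid | CC#C[C@@]1(C)OC(=O)C(C(O)=O)=C1O | intermediate
9 | (R)-4-hydroxy-5-methyl-5-(prop-1-yn-1-yl)furan-2(5H)-one | CC#C[C@@]1(C)OC(=O)C=C1O | intermediate
10 | (R)-4-(methoxymethoxy)-5-methyl-5-(prop-1-yn-1-yl)furan-2(5H)-one | CC#C[C@@]1(C)OC(=O)C=C1OCOC | intermediate
11 | alkenylzirconocene chloride from 10 (Zr on the methyl-bearing carbon, H and Zr cis) | C/C(=C\[C@@]1(C)OC(=O)C=C1OCOC)[Zr](Cl)(C1C=CC=C1)C1C=CC=C1 | intermediate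
12 | (R)-5-[(E)-2-iodoprop-1-en-1-yl]-4-(methoxymethoxy)-5-methylfuran-2(5H)-one | C/C(I)=C\[C@@]1(C)OC(=O)C=C1OCOC | intermediate
13 | but-3-yn-1-ol | C#CCCO | starting material
14 | benzyl chloride | ClCc1ccccc1 | starting material
15 | (E)-alkenyl(dimethyl)alane of the dimethylaluminium alkoxide of 13 (CH3 and Al cis) | C[Al](C)/C=C(\C)CCO[Al](C)C | intermediate
16 | (E)-3-methyl-5-phenylpent-3-en-1-ol | OCC/C(C)=C/Cc1ccccc1 | intermediate
17 | (E)-(5-bromo-3-methylpent-2-en-1-yl)benzene | BrCC/C(C)=C/Cc1ccccc1 | intermediate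
18 | (S)-3-bromo-2-methylpropan-1-ol | OC[C@H](C)CBr | starting material
19 | [(E)-3-methyl-5-phenylpent-3-en-1-yl]magnesium bromide | Br[Mg]CC/C(C)=C/Cc1ccccc1 | intermediate
20 | chloromagnesium (S)-3-bromo-2-methylpropan-1-olate | Cl[Mg]OC[C@H](C)CBr | intermediate
21 | (R,E)-2,6-dimethyl-8-phenyloct-6-en-1-ol | OC[C@H](C)CCC/C(C)=C/Cc1ccccc1 | intermediate
22 | (R,E)-(8-iodo-3,7-dimethyloct-2-en-1-yl)benzene | IC[C@H](C)CCC/C(C)=C/Cc1ccccc1 | intermediate
23 | [(S,E)-2,6-dimethyl-8-phenyloct-6-en-1-yl]lithium | [Li]C[C@H](C)CCC/C(C)=C/Cc1ccccc1 | intermediate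
24 | [(R,E)-2,6-dimethyl-8-phenyloct-6-en-1-yl]zinc chloride | Cl[Zn]C[C@H](C)CCC/C(C)=C/Cc1ccccc1 | intermediate
25 | (R)-4-(methoxymethoxy)-5-methyl-5-[(1E,4R,8E)-2,4,8-trimethyl-10-phenyldeca-1,8-dien-1-yl]furan-2(5H)-one | C/C(=C\[C@@]1(C)OC(=O)C=C1OCOC)C[C@H](C)CCC/C(C)=C/Cc1ccccc1 | intermediate
26 | (R)-4-hydroxy-5-methyl-5-[(1E,4R,8E)-2,4,8-trimethyl-10-phenyldeca-1,8-dien-1-yl]furan-2(5H)-one | C/C(=C\[C@@]1(C)OC(=O)C=C1O)C[C@H](C)CCC/C(C)=C/Cc1ccccc1 | intermediate
27 | (4R,5R)-4-hydroperoxy-4-hydroxy-5-methyl-5-[(1E,4R,8E)-2,4,8-trimethyl-10-phenyldeca-1,8-dien-1-yl]dihydrofuran-2(3H)-one | C/C(=C\[C@@]1(C)OC(=O)C[C@@]1(O)OO)C[C@H](C)CCC/C(C)=C/Cc1ccccc1 | intermediate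
28 | 5-(acetoxymercurio) derivative of 29 (Hg on C5, trans to the peroxide oxygen on C6) | C/C(=C\Cc1ccccc1)CCC[C@@H](C)C[C@]1(C)[C@@H]([Hg]OC(C)=O)[C@@]2(C)OC(=O)C[C@@]2(O)OO1 | intermediate
29 | CNP0361739.2: (3R,4R,6R)-3-hydroxy-4,6-dimethyl-6-[(2R,6E)-2,6-dimethyl-8-phenyloct-6-en-1-yl]-1,2-dioxane whose C3 and C4 are cis-bridged by –CH2–C(=O)–O– (γ-lactone, oxygen on C4) | C/C(=C\Cc1ccccc1)CCC[C@@H](C)C[C@]1(C)C[C@@]2(C)OC(=O)C[C@@]2(O)OO1 | target

**Count and risks**

Total step count: 12. Longest linear sequence: 8 steps (1, 2, 3, 4, 5, 10, 11, 12); the chain branch (6, 7, 8, 9) joins at step 10.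

Steps most likely to fail:

Step 2. What may go wrong: the chloride set free competes with the carboxylate for dichloroepoxide 5 (an α-chloro acyl chloride that later cyclises with overall retention), or the tertiary propargylic C–O bond ionises partly, so that the inversion at C4 is eroded; the amidine base may also be acylated. Fallback (known chemistry): setting out from 2 and commercial methyl pyruvate, the rhodium-catalysed alkynylation of step 1 is run on the α-keto ester, using the ligand antipode that gives the R alcohol since no inversion follows, to give methyl (R)-2-hydroxy-2-methylpent-3-ynoate F1. Acetylation (Ac2O, DMAP, Et3N) gives methyl (R)-2-acetoxy-2-methylpent-3-ynoate F2, and Lacey–Dieckmann cyclisation (LiHMDS, THF, −78 to 0 °C) closes the furanone, returning to the route at 9.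

Step 12. What may go wrong: the mercurinium ion is captured by the tetronate oxygen instead of the perhydrate, or Hg(OAc)2 and H2O2 are diverted to the remote C12=C13 alkene. Fallback: setting out from 26, Hg(OAc)2 alone (CH2Cl2, 0 °C, no peroxide present) is allowed to give the 5-endo oxymercuration product, the bicyclic enol ether mercurial F3, which only the alkene next to the internal nucleophile can form. F3 is then treated with anhydrous H2O2 and catalytic HClO4, which re-opens the tertiary C6–O bond through the same mercurinium ion (Hg anti, so the configuration at C6 is kept) and lets the C6 hydroperoxide close onto the C3 ketone; the route is rejoined at 28 and finished with Bu3SnH.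

Step 1. What may go wrong: poor enantiofacial discrimination or haloform-type cleavage of the trichloromethyl ketone under the catalytic conditions. Fallback: setting out from 1, 1-propynylmagnesium bromide (THF, −78 °C) gives racemic carbinol F4. The conditions of step 2 then give, through racemic dichloroepoxide F5 and racemic acyl chloride F6, racemic ester F7, and those of step 3 give, through racemic acid F8, racemic tetronic acid F9. Classical resolution of this strong vinylogous acid by crystallisation with 1-phenylethylamine (whichever enantiomer makes the salt of the R acid the less soluble) gives salt F10, and acidification returns to the route at 9.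

**Further compounds**

F1 | step 2 | methyl (R)-2-hydroxy-2-methylpent-3-ynoate | CC#C[C@@](C)(O)C(=O)OC
F2 | step 2 | methyl (R)-2-acetoxy-2-methylpent-3-ynoate | CC#C[C@@](C)(OC(C)=O)C(=O)OC
F3 | step 12 | 5-endo oxymercuration product of 26 (enol oxygen bonded to C6, AcOHg on C5 trans to it) | C/C(=C\Cc1ccccc1)CCC[C@@H](C)C[C@]1(C)[C@@H]([Hg]OC(C)=O)[C@@]2(C)OC(=O)C=C2O1
F4 | step 1 | rac-1,1,1-trichloro-2-methylpent-3-yn-2-ol | CC#CC(C)(O)C(Cl)(Cl)Cl
F5 | step 1 | rac-2,2-dichloro-3-methyl-3-(prop-1-yn-1-yl)oxirane | CC#CC1(C)OC1(Cl)Cl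
F6 | step 1 | rac-1-tert-butyl 3-(1-chloro-2-methyl-1-oxopent-3-yn-2-yl) propanedioate | CC#CC(C)(OC(=O)CC(=O)OC(C)(C)C)C(Cl)=O
F7 | step 1 | rac-tert-butyl 4-hydroxy-5-methyl-2-oxo-5-(prop-1-yn-1-yl)-2,5-dihydrofuran-3-carboxylate | CC#CC1(C)OC(=O)C(C(=O)OC(C)(C)C)=C1O
F8 | step 1 | rac-4-hydroxy-5-methyl-2-oxo-5-(prop-1-yn-1-yl)-2,5-dihydrofuran-3-carboxylic acid | CC#CC1(C)OC(=O)C(C(O)=O)=C1O
F9 | step 1 | rac-4-hydroxy-5-methyl-5-(prop-1-yn-1-yl)furan-2(5H)-one | CC#CC1(C)OC(=O)C=C1O
F10 | step 1 | 1-phenylethylammonium salt of 9 (amine stereochemistry not shown) | CC#C[C@@]1(C)OC(=O)C=C1[O-].CC([NH3+])c1ccccc1
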